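No equilibrium constant can give the product of these flasks, since the step from intermediate A to product has no way back. The amount depends on time.

- gamma: substrate 20 mM; coupling partner 1.00 equiv; time 2.0 min
- eta: substrate 20 mM; coupling partner 2.50 equiv; time 2.0 min

    substrate + coupling partner ⇌ intermediate A (K1 = 120 M⁻¹, k1 = 16.3 M⁻¹ s⁻¹)
    coupling partner + intermediate A ⇌ intermediate B (K2 = 100 M⁻¹, k2 = 0.176 M⁻¹ s⁻¹)
    intermediate A → product (k3 = 0.00978 s⁻¹)
    intermediate B ⇌ intermediate C (K4 = 0.716, k4 = 0.00200 s⁻¹)
    intermediate B ⇌ intermediate D (K5 = 0.56, k5 = 0.0939 s⁻¹)
    coupling partner ⇌ dormant form (K6 = 2.0, k6 = 0.130 s⁻¹)

- which of these there is most of at the end, counted by the substrate in it, gamma (intermediate A / substrate / intermediate B / product)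
- which of these there is most of at the end, counted by the substrate in it, eta (intermediate A / substrate / intermediate B / product)
- how much there is at the end of the one of these that leads, in percent of the substrate charged: gamma
- how much there is at the end of the one of these that leads, in percent of the substrate charged: eta

Product has one source, so its rate is the rate constant of that step times [intermediate A]. Over a run this sums to a simple rule. The drain number, the rate constant of the product step times the reaction time, multiplies the mean share of substrate held as intermediate A to give the share turned into product:

drain number = 0.00978 s⁻¹ × 2.0 min = 1.17

What remains is the mean. In gamma, substrate binds with a forward half-life of 2.1 s, partner as charged, and the partner and dormant form relax with a half-life of 3.55 s. Both are short against 2.0 min, so this reckoning treats both steps as a pre-equilibrium. Intermediate B forms with a forward half-life of 3.3 min in gamma, longer than the run, so it is left out. With c, one plus the dormant constant over the binding constant, and the excess of partner over substrate: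

[intermediate A] = [substrate] × ([substrate] + excess) / c, with c = 25.0 mM

[substrate] + [intermediate A] + [product] = 20 mM

In gamma the excess is zero. Before any product forms, intermediate A holds 34.4%. Keeping that share throughout would give 40.4% product, which is too high, as the share falls when product forms. At that product, intermediate A holds 15.5%. The straight-line mean of start and end then gives a second pass, and that end state a third:

product, gamma: 29.3%, then 32.1%

Between these passes stands 30.7%, which leaves 49.6% substrate, so substrate leads in gamma.

In eta the excess is 30.0 mM, and intermediate A starts at 60.3%. The same passes give:

product, eta: 45.1%, then 54.1%

Their mean is 49.6%, with 21.3% substrate and 29.1% intermediate A, so product leads in eta. Intermediate B stays left out in eta too: the reckoning puts free partner at 11.4 mM by the end, and at that level intermediate A forms intermediate B with a forward half-life of 5.75 min, longer than the run.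

The forecast gives substrate at 49% for gamma and product at 47% for eta, with “product builds only through the slow first-order drain of A”.

The simulation gives substrate at 50.3% for gamma, with 29.5% product, and product at 45.8% for eta.

Divided by the drain number, these products give a mean share of intermediate A of 25.1% in gamma, against 26.2% reckoned, and 39.1% in eta, against 42.4% reckoned. Neither flask has come to rest. At 20.0 min the drain number is 11.7. Gamma then holds 82.8% product, a mean share of 7.05%, with 14.1% substrate still unbound. Eta holds 90.7% product, a mean share of 7.73%, with 0.546% substrate and 3.35% intermediate B.

(All constants are those of an exercise; the result is computed.)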